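At late times the alder and cedar runs hold low target readings, between 1% and 6%, so they give a number to carry. The late share is the target divided by the starting material turned over, pooled from the last 4 readings of both runs: 4.94%, a reading that carries the scatter of the runs.

in all of them: starting material 0.0020 M
- alder: partner 3.6 mM (fed, over 2.0 min); reagent 4 mM; protic impurity 0.14 mM; capture agent 0.20 mM; run made earlier
- cedar: partner 3.6 mM (fed, over 2.0 min); reagent 4 mM; protic impurity 0.22 mM; capture agent 0.20 mM; run made earlier
- flask: partner 3.60 mM (fed, over 2.0 min); reagent 4.00 mM; protic impurity 0.100 mM; capture agent 0.200 mM; time 2.0 h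

| run | time / h | target / % | starting material / % |
|---|---|---|---|
| alder | 0.0222 | 20 | 46 |
| alder | 0.0667 | 4 | 29 |
| alder | 0.167 | 3 | 25 |
| alder | 0.417 | 6 | 24 |
| alder | 1.00 | 3 | 23 |
| alder | 2.50 | 3 | 28 |
| cedar | 0.0222 | 18 | 44 |
| cedar | 0.0667 | 7 | 26 |
| cedar | 0.167 | 6 | 25 |
| cedar | 0.417 | 6 | 23 |
| cedar | 1.00 | 2 | 23 |
| cedar | 2.50 | 1 | 22 |

(readings scatter by 1.5 percentage points)



- the best time, 2.0 h at the latest, for target, in min
- the amount of target, in percent of the starting material charged, at that time

In alder, the same ratio stands at 37.0% after 1.332 min but at 5.63% after 4.002 min. Two chemists dispute when that fall begins, and no sample lies between those times to part them.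

The first made the forecast: best at 1.5 min, with 23%, still inside the feed. Its ground is “That drop implies extra target loss once enough partner is present.”

The second holds that the target grows in step with the feed and falls only afterwards. Scaling alder's first reading up to the end of the feed, this view puts the best at 2.0 min, with 30.0%.

The flask gives its best at 1.50 min, with 20.3%, so the forecast stands. At 2 min this flask holds 17.3%, less than the second view's figure.

    starting material + reagent → open intermediate (k = 2.80 L mol⁻¹ s⁻¹)
    reagent + partner → second intermediate (k = 5.20 L mol⁻¹ s⁻¹)
    open intermediate + second intermediate → target (k = 340 L mol⁻¹ s⁻¹)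
    target ⇌ isomer of the product (K = 15.0, k = 0.0230 s⁻¹)
    starting material + protic impurity → quenched substrate (k = 100 L mol⁻¹ s⁻¹)
    open intermediate + capture agent → trapped intermediate (k = 26.0 L mol⁻¹ s⁻¹)

In this flask, the forward passing of target into isomer of the product has a half-life of 0.50 min at 1.726 min, shorter than the feed and short against the 2.0 h allowed; the second view keeps the case of a half-life long against the feed. The peak is the kinetic side of kinetic against thermodynamic control, and at 2.00 h this flask holds 59.9% of isomer of the product. The late share of the 73.5% turned over in this flask gives 3.63% of target, and this flask holds 3.99%. The neighbour with 0.0010 M of reagent turns over 24.2%, so the late share gives 1.20%, and that neighbour ends with 1.05%.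

The runs come from a simulation with constants of no real substance.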